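**Retrosynthetic overview**
1. Target 11 ⇐ B-ring dihydrocoumarin 10: double methyl addition to the lactone unveils the 2′-OH and the tertiary carbinol together, and the acetates fall in the same flask.
2. 10 ⇐ propanoic acid 9: the key disconnection is the aryl C2′–O bond, made by a carboxylate-directed C–H lactonisation (new). The tether can only reach C2′.
3. 9 ⇐ aryl bromide 6 + acrylic acid (Heck coupling, then hydrogenation in the same flask).
4. 6 ⇐ isoflavone 5 ⇐ phloroglucinol + 5-bromohomovanillic acid 2; the pyranone ring is closed through the O1–C2 bond.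
5. Ring order: A and B rings are bought; pyranone ring in step 2; temporary lactone ring in step 5, opened in step 6.

Assumption: the target SMILES has no stereocentre and no stereogenic double bond, so the compound is achiral and no enantiocontrol is needed.

**Step 1**
Reactants: 1 homovanillic acid [2-(4-hydroxy-3-methoxyphenyl)acetic acid]
Product: 2 2-(3-bromo-4-hydroxy-5-methoxyphenyl)acetic acid
Conditions: Br2 (1.05 equiv), AcOH, 15 °C → rt
Reagents that add atoms: bromine, BrBr
Why: Electrophilic aromatic bromination in which the free phenol directs to its only open ortho position (para is blocked), as in the bromination of vanillin.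

**Step 2**
Reactants: 2 2-(3-bromo-4-hydroxy-5-methoxyphenyl)acetic acid; 3 phloroglucinol (benzene-1,3,5-triol)
Product: 5 3-(3-bromo-4-hydroxy-5-methoxyphenyl)-5,7-dihydroxy-4H-chromen-4-one, via deoxybenzoin 4 (not isolated)
Conditions: BF3·OEt2 (as solvent), 85 °C; then DMF, MsCl, 70 °C; aq. NaOAc work-up
Reagents that add atoms: N,N-dimethylformamide (supplies C-2), CN(C)C=O
Why: BF3-mediated Friedel–Crafts C-acylation of the symmetric phloroglucinol gives the deoxybenzoin, whose active methylene is formylated by the DMF/MsCl Vilsmeier-type reagent, after which the ortho phenol adds and dimethylamine is lost to close the pyranone through the O1–C2 bond (one-pot deoxybenzoin route to isoflavones).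

**Step 3**
Reactants: 5 3-(3-bromo-4-hydroxy-5-methoxyphenyl)-5,7-dihydroxy-4H-chromen-4-one
Product: 6 3-(4-acetoxy-3-bromo-5-methoxyphenyl)-4-oxo-4H-chromene-5,7-diyl diacetate
Conditions: Ac2O, pyridine, DMAP (cat.), rt
Reagents that add atoms: acetic anhydride, CC(=O)OC(C)=O
Why: DMAP-catalysed O-acylation caps all three phenols (including the chelated 5-OH), so the 4′-oxygen cannot lactonise with the coming side chain and the rings are shielded from the oxidant of step 5; the acetates are later removed by the Grignard reagent itself.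

**Step 4**
Reactants: 6 3-(4-acetoxy-3-bromo-5-methoxyphenyl)-4-oxo-4H-chromene-5,7-diyl diacetate; 7 acrylic acid
Product: 9 3-[2-acetoxy-5-(5,7-diacetoxy-4-oxo-4H-chromen-3-yl)-3-methoxyphenyl]propanoic acid, via cinnamic acid 8 (not isolated)
Conditions: Pd(OAc)2 (5 mol %), P(o-tol)3 (10 mol %), Et3N, MeCN, 90 °C; then H2 (1 atm), 10 % Pd/C, rt
Reagents that add atoms: none
Why: Mizoroki–Heck coupling of the aryl bromide with acrylic acid gives the (E)-cinnamic acid, whose unhindered, electron-poor C=C is hydrogenated over Pd/C in the same flask much faster than the chromone C2=C3 bond (one-pot Heck/hydrogenation).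

**Step 5**
Reactants: 9 3-[2-acetoxy-5-(5,7-diacetoxy-4-oxo-4H-chromen-3-yl)-3-methoxyphenyl]propanoic acid
Product: 10 3-(5-acetoxy-6-methoxy-2-oxo-3,4-dihydro-2H-chromen-8-yl)-4-oxo-4H-chromene-5,7-diyl diacetate
Conditions: Pd(OAc)2 (10 mol %), Ac-Gly-OH (20 mol %), PhI(OAc)2 (1.5 equiv), KOAc (1 equiv), t-BuOH, 80 °C
Reagents that add atoms: none
Why: Proposed new method: carboxylate-directed Pd(II)/Pd(IV) C(sp2)–H lactonisation of a flexible 3-arylpropanoic acid, in which the bound carboxylate delivers Pd(II) (Ac-Gly-OH-assisted concerted metalation–deprotonation) to C2′, the only C–H ortho to the tether (the other ortho carbon carries OAc; C2′ is also para to OMe and so the most nucleophilic B-ring carbon, and the chromone C4=O can serve as a second hemilabile donor), PhI(OAc)2 oxidises the seven-membered palladacycle to Pd(IV), and intramolecular C–O reductive elimination closes the six-membered lactone, forming the C2′–O bond with tether-enforced regiocontrol; the closest known reaction type is the Pd/PhI(OAc)2 C–H lactonisation of 2-arylbenzoic acids and α,α-disubstituted arylacetic acids, not yet shown for an unbiased hydrocinnamic acid at a doubly flanked C–H or on an isoflavone.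

**Step 6**
Reactants: 10 3-(5-acetoxy-6-methoxy-2-oxo-3,4-dihydro-2H-chromen-8-yl)-4-oxo-4H-chromene-5,7-diyl diacetate
Product: 11 3-[2,4-dihydroxy-3-(3-hydroxy-3-methylbutyl)-5-methoxyphenyl]-5,7-dihydroxy-4H-chromen-4-one (target)
Conditions: MeMgBr (12 equiv), THF, −78 → 0 °C; then H2O/NH4Cl buffer (pH ≈ 6), 0 °C
Reagents that add atoms: methylmagnesium bromide, C[Mg]Br
Why: Grignard addition in which the aryl acetates are cleaved first at low temperature, the resulting 5,7-diphenoxide deactivates the chromone toward nucleophiles, and double methyl addition to the aryl lactone releases the 2′-phenoxide and builds the tertiary carbinol, the buffered quench avoiding acid-mediated chroman formation.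

**Compound list**
1 | homovanillic acid, 2-(4-hydroxy-3-methoxyphenyl)acetic acid | COc1cc(CC(=O)O)ccc1O | starting material
2 | 2-(3-bromo-4-hydroxy-5-methoxyphenyl)acetic acid | COc1cc(CC(=O)O)cc(Br)c1O | intermediate
3 | phloroglucinol, benzene-1,3,5-triol | Oc1cc(O)cc(O)c1 | starting material
4 | 2-(3-bromo-4-hydroxy-5-methoxyphenyl)-1-(2,4,6-trihydroxyphenyl)ethan-1-one (deoxybenzoin) | COc1cc(CC(=O)c2c(O)cc(O)cc2O)cc(Br)c1O | intermediate
5 | 3-(3-bromo-4-hydroxy-5-methoxyphenyl)-5,7-dihydroxy-4H-chromen-4-one | COc1cc(-c2coc3cc(O)cc(O)c3c2=O)cc(Br)c1O | intermediate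
6 | 3-(4-acetoxy-3-bromo-5-methoxyphenyl)-4-oxo-4H-chromene-5,7-diyl diacetate | COc1cc(-c2coc3cc(OC(C)=O)cc(OC(C)=O)c3c2=O)cc(Br)c1OC(C)=O | intermediate
7 | acrylic acid | C=CC(=O)O | starting material
8 | (E)-3-[2-acetoxy-5-(5,7-diacetoxy-4-oxo-4H-chromen-3-yl)-3-methoxyphenyl]prop-2-enoic acid (cinnamic acid) | COc1cc(-c2coc3cc(OC(C)=O)cc(OC(C)=O)c3c2=O)cc(/C=C/C(=O)O)c1OC(C)=O | intermediate
9 | 3-[2-acetoxy-5-(5,7-diacetoxy-4-oxo-4H-chromen-3-yl)-3-methoxyphenyl]propanoic acid | COc1cc(-c2coc3cc(OC(C)=O)cc(OC(C)=O)c3c2=O)cc(CCC(=O)O)c1OC(C)=O | intermediate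
10 | 3-(5-acetoxy-6-methoxy-2-oxo-3,4-dihydro-2H-chromen-8-yl)-4-oxo-4H-chromene-5,7-diyl diacetate | COc1cc(-c2coc3cc(OC(C)=O)cc(OC(C)=O)c3c2=O)c2OC(=O)CCc2c1OC(C)=O | intermediate
11 | 3-[2,4-dihydroxy-3-(3-hydroxy-3-methylbutyl)-5-methoxyphenyl]-5,7-dihydroxy-4H-chromen-4-one | COc1cc(-c2coc3cc(O)cc(O)c3c2=O)c(O)c(CCC(C)(C)O)c1O | target

**Totals**
Total step count: 6. Longest linear sequence: 6 steps (1 → 2 → 5 → 6 → 9 → 10 → 11).

**Steps most likely to fail**

Step 5 (the proposed new lactonisation) is the main risk. Palladation must occur at a C–H flanked on both sides, C–OAc reductive elimination can compete with lactone formation, and slow acyl transfer from the 4′-acetate to the carboxylate could give the isomeric 4′-O-lactone. The fallback uses known chemistry and sets out from 9. Electrophilic bromination with NBS in MeCN at rt, expected para to the methoxy group, gives 3-[2-acetoxy-6-bromo-5-(5,7-diacetoxy-4-oxo-4H-chromen-3-yl)-3-methoxyphenyl]propanoic acid F2. A copper(I)-mediated Ullmann-type coupling of the aryl bromide with its own carboxylate (copper(I) thiophene-2-carboxylate, DMF, 110 °C) then closes the lactone; any acetate lost is put back with Ac2O/pyridine. This returns to the route at 10.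

Step 6 is the second risk. The Grignard reagent could attack the chromone before the acetates are gone, and the hindered 4′- and 5-acetates may cleave slowly. The fallback sets out from 10 and separates deprotection from C–C bond formation. Methanolysis (K2CO3, MeOH, 0 °C) removes the three acetates and opens the lactone to methyl 3-[3-(5,7-dihydroxy-4-oxo-4H-chromen-3-yl)-2,6-dihydroxy-5-methoxyphenyl]propanoate F3. This is then treated with excess MeMgBr and CeCl3 in THF: the four phenols are deprotonated first, which shuts down the chromone, and the organocerium reagent adds twice to the alkyl ester. Re-lactonisation of F3 to either phenol is harmless, since both lactones give the same product. This returns to the route at 11.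

Step 4 is the third risk. Acetates may be lost under Et3N at 90 °C, the Pd/C may be poisoned by the phosphine and ammonium salts of the Heck stage, and the chromone C2=C3 bond may be over-reduced. The fallback sets out from 6 and avoids both the alkene and the hydrogenation. A Negishi sp2–sp3 coupling with [3-(tert-butoxy)-3-oxopropyl]zinc bromide (Pd(OAc)2, SPhos, THF, 40 °C) gives tert-butyl 3-[2-acetoxy-5-(5,7-diacetoxy-4-oxo-4H-chromen-3-yl)-3-methoxyphenyl]propanoate F1. The tert-butyl ester is then cleaved with TFA in CH2Cl2, which leaves the aryl acetates intact. This returns to the route at 9.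

**Further compounds**
F1 | step 4 | tert-butyl 3-[2-acetoxy-5-(5,7-diacetoxy-4-oxo-4H-chromen-3-yl)-3-methoxyphenyl]propanoate | COc1cc(-c2coc3cc(OC(C)=O)cc(OC(C)=O)c3c2=O)cc(CCC(=O)OC(C)(C)C)c1OC(C)=O
F2 | step 5 | 3-[2-acetoxy-6-bromo-5-(5,7-diacetoxy-4-oxo-4H-chromen-3-yl)-3-methoxyphenyl]propanoic acid | COc1cc(-c2coc3cc(OC(C)=O)cc(OC(C)=O)c3c2=O)c(Br)c(CCC(=O)O)c1OC(C)=O
F3 | step 6 | methyl 3-[3-(5,7-dihydroxy-4-oxo-4H-chromen-3-yl)-2,6-dihydroxy-5-methoxyphenyl]propanoate | COC(=O)CCc1c(O)c(-c2coc3cc(O)cc(O)c3c2=O)cc(OC)c1O
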